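**Retrosynthetic overview**

1. The strategy rests on ring A: a hexasubstituted benzene whose substituents alternate, with oxygen on C2, C4 and C6 and carbon on C1 (hexanoyl), C3 and C5 (two identical (R)-CH(i-Pr)–trione side arms). A 3-siloxy vinylketene and a siloxyalkyne deliver exactly this alternation.
2. The last C–C bond is C1–acyl (Friedel–Crafts at the one free ring carbon). Before that, ring A is cut at C2–C3, C4–C5 and C1–C2 into a 2-alkyl-3-siloxycyclobutenone and a siloxyalkyne (benzannulation).
3. Both partners are the same enantioenriched siloxyalkyne; part of it takes up ketene in a [2+2] reaction to become the cyclobutenone. Because two copies of one fragment are joined, the minor enantiomer should end mainly in a separable meso diastereomer.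
4. The siloxyalkyne comes from a terminal alkyne made by enantioselective conjugate alkynylation of isobutylidene syncarpic acid, which sets both CH centres.
5. Ring order: the two trione rings are bought as syncarpic acid, the four-membered ring is made next, and ring A is closed last. The trione enols travel as benzyl ethers (removed by hydrogenolysis) and the phenols as silyl ethers (removed by fluoride).

Key step: step 6

Assumption: in step 2 the ligand antipode that gives (S)-6 is fixed by a pilot run; both antipodes of the P,N-ligand are available, so the choice does not change the route.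

Naming remark: "Bn-arm" stands for (1R)-1-[2-(benzyloxy)-3,3,5,5-tetramethyl-4,6-dioxocyclohex-1-en-1-yl]-2-methylpropyl. The spatial arrangement of this CH centre is the same in every compound from 8 onward; where the formal descriptor changes, this is noted.

**Route**

Step 1
Reactants: 1 syncarpic acid (2,2,4,4-tetramethylcyclohexane-1,3,5-trione); 2 isobutyraldehyde
Product: 4 2,2,4,4-tetramethyl-6-(2-methylpropylidene)cyclohexane-1,3,5-trione, via Mannich base 3 (not isolated)
Conditions: piperidine (1.05 equiv), CH2Cl2, rt; then 1 M HCl (aq), 0 °C; 4 is used at once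
Reagents that add atoms: none
Why: Knoevenagel condensation run through the Mannich base, in which piperidine, the aldehyde and the acidic trione give 3 and acid then expels piperidinium to leave the alkylidene trione; the detour through 3 should suppress a second Michael addition of 1 to 4.

Step 2
Reactants: 4; 5 trimethylsilylacetylene
Product: 6 5-hydroxy-2,2,6,6-tetramethyl-4-[(3S)-4-methyl-1-(trimethylsilyl)pent-1-yn-3-yl]cyclohex-4-ene-1,3-dione
Conditions: Cu(OAc)2·H2O (10 mol %), sodium L-ascorbate NaC6H7O6 (20 mol %), N-PINAP (11 mol %, the unlike diastereomer, as the enantiomer that furnishes (S)-6), 5 (5 equiv), H2O/t-BuOH, 0 °C; then 1 M HCl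
Reagents that add atoms: none
Why: Copper-catalysed enantioselective conjugate alkynylation of an alkylidene 1,3-dicarbonyl acceptor, in which ascorbate reduces divalent copper to the monovalent copper acetylide of 5, which adds to the β-carbon of the symmetrical trione 4 (no E/Z issue) while the chiral P,N-ligand selects the alkene face; the new CH centre is (S) here only because silicon outranks oxygen, and it has the spatial arrangement of the (R) centres of the target.

Step 3
Reactants: 6
Product: 8 5-(benzyloxy)-2,2,6,6-tetramethyl-4-[(3R)-4-methylpent-1-yn-3-yl]cyclohex-4-ene-1,3-dione, via potassium enolate 7 (not isolated)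
Conditions: K2CO3 (2.5 equiv), MeOH, rt; evaporate to dryness; then BnBr (1.3 equiv), DMF, rt
Reagents that add atoms: benzyl bromide BrCc1ccccc1
Why: Protodesilylation of the alkynylsilane by methanolic carbonate leaves enolate 7, whose Williamson-type alkylation in DMF should go on oxygen because the enolate carbon is already fully substituted and shielded by the branched side chain; the two enolate oxygens are equivalent by rotation about the ring–CH bond, so only one enol ether can form.

Step 4
Reactants: 8
Product: 11 5-(benzyloxy)-2,2,6,6-tetramethyl-4-[(3R)-4-methyl-1-(triisopropylsilyloxy)pent-1-yn-3-yl]cyclohex-4-ene-1,3-dione, via lithium acetylide 9 (not isolated), via lithium ynolate 10 (not isolated)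
Conditions: LiN(SiMe3)2 (2.2 equiv), THF, −78 °C; t-BuOOH (1.05 equiv, in decane), −78 → 0 °C; then i-Pr3SiOTf (1.3 equiv), −78 → 0 °C
Reagents that add atoms: tert-butyl hydroperoxide CC(C)(C)OO; triisopropylsilyl trifluoromethanesulfonate CC(C)[Si](OS(=O)(=O)C(F)(F)F)(C(C)C)C(C)C
Why: Oxidation of a lithium acetylide with lithium tert-butyl peroxide (oxygen transfer with tert-butoxide as leaving group) gives ynolate 10, which the bulky silyl triflate silylates on oxygen to the ynol silyl ether; the amide base is non-nucleophilic toward the hindered ketone and the vinylogous ester and cannot remove the non-enolisable propargylic hydrogen, so the CH centre is kept.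

Step 5
Reactants: 11 (about half of the batch)
Product: 12 5-(benzyloxy)-2,2,6,6-tetramethyl-4-{(1R)-2-methyl-1-[4-oxo-2-(triisopropylsilyloxy)cyclobut-1-en-1-yl]propyl}cyclohex-4-ene-1,3-dione
Conditions: ketene (gas, excess, from thermal cracking of diketene), CH2Cl2, 0 °C → rt
Reagents that add atoms: ketene C=C=O
Why: [2+2] cycloaddition of ketene with an electron-rich siloxyalkyne, in which the nucleophilic arm-bearing alkyne carbon bonds to the ketene carbonyl carbon, so the 2-alkyl-3-siloxycyclobutenone should form as a single regioisomer.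

Step 6
Reactants: 12; 11
Product: 17 2,4-bis{(1R)-1-[2-(benzyloxy)-3,3,5,5-tetramethyl-4,6-dioxocyclohex-1-en-1-yl]-2-methylpropyl}-3,5-bis(triisopropylsilyloxy)phenol, via vinylketene 13 (not isolated), via vinylcyclobutenone 14 (not isolated), via dienylketene 15 (not isolated), via cyclohexadienone 16 (not isolated)
Conditions: 11 (1.1 equiv), toluene (0.2 M, degassed), sealed tube, 80 → 110 °C
Reagents that add atoms: none
Why: Proposed new method: thermal 4π electrocyclic opening of 12 should give siloxy vinylketene 13, which adds 11 in a [2+2] cycloaddition (arm-bearing alkyne carbon to the ketene carbonyl carbon, forming C2–C3 and C4–C5) to give 14; reversible 4π opening of 14 gives dienylketene 15, whose 6π electrocyclisation forms C1–C2 and closes ring A as a six-membered carbocycle, and dienone 16 tautomerises to phenol 17. The closest known reaction is the Danheiser benzannulation of 3-alkyl- or 3-aryl-cyclobutenones with siloxyalkynes to resorcinol monosilyl ethers; a 3-siloxycyclobutenone as the four-carbon partner is not established, and its push–pull stabilisation may call for the upper end of the temperature range. No lasting stereocentre is formed (the sp3 ring carbon of 14 becomes sp2), and the two CH centres carry no enolisable hydrogen under neutral thermal conditions, so they should pass through unchanged. The selectivity needed is regiochemical and is secured by the polarity of the ynol ether toward the ketene, which puts both arms beside the alkyne-derived oxygen-bearing carbon C4 and leaves C1 as the only ring CH. The dienylketene isomer with the wrong alkene geometry can return through 14, so both isomers should funnel to 17. The benzyl enol ethers remove the acidic trione proton, which would otherwise protonate the ynol ether or add to the ketene.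

Step 7
Reactants: 17; 18 hexanoyl chloride
Product: 19 1-[3,5-bis{(1R)-1-[2-(benzyloxy)-3,3,5,5-tetramethyl-4,6-dioxocyclohex-1-en-1-yl]-2-methylpropyl}-2-hydroxy-4,6-bis(triisopropylsilyloxy)phenyl]hexan-1-one
Conditions: 18 (1.3 equiv), TiCl4 (2.2 equiv), CH2Cl2, −78 → −30 °C; cold aqueous work-up
Reagents that add atoms: none
Why: Friedel–Crafts acylation of a phloroglucinol-type ring at its only unsubstituted carbon, delivered ortho to the titanium-bound phenol oxygen; at low temperature the benzyl enol ethers and the aryl silyl ethers should survive the Lewis acid.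

Step 8
Reactants: 19
Product: 20 1-[2-hydroxy-3,5-bis{(1R)-1-(2-hydroxy-3,3,5,5-tetramethyl-4,6-dioxocyclohex-1-en-1-yl)-2-methylpropyl}-4,6-bis(triisopropylsilyloxy)phenyl]hexan-1-one
Conditions: H2 (1 atm), Pd/C (10 wt % palladium on carbon, cat.), EtOAc, rt
Reagents that add atoms: none
Why: Catalytic hydrogenolysis of the two benzylic C–O bonds of the vinylogous benzyl esters frees both trione enols under neutral conditions, so neither acid nor base is present to drive the neighbouring phenol onto the enol ether carbon (pyran closure) or to reverse the Michael-type C–C bonds; the hydrogen-bonded aryl ketone, the tetrasubstituted enol alkenes and the silyl ethers should be inert at 1 atm.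

Step 9
Reactants: 20
Product: 21 myrtucommulone F
Conditions: Bu4NF (6 equiv), AcOH (6 equiv), THF, 0 °C → rt
Reagents that add atoms: none
Why: Fluoride cleavage of the two aryl silyl ethers (Si–F bond formation with the phenol as leaving group), buffered with acetic acid so that no strongly basic phenoxide is present that could epimerise the CH centres by retro-Michael and re-addition.

**Compound list**

1 | syncarpic acid (2,2,4,4-tetramethylcyclohexane-1,3,5-trione) | CC1(C)C(=O)CC(=O)C(C)(C)C1=O | starting material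
2 | isobutyraldehyde | CC(C)C=O | starting material
3 | Mannich base, 5-hydroxy-2,2,6,6-tetramethyl-4-[2-methyl-1-(piperidin-1-yl)propyl]cyclohex-4-ene-1,3-dione (racemic) | CC(C)C(N1CCCCC1)C2=C(O)C(C)(C)C(=O)C(C)(C)C2=O | intermediate
4 | 2,2,4,4-tetramethyl-6-(2-methylpropylidene)cyclohexane-1,3,5-trione | CC(C)C=C1C(=O)C(C)(C)C(=O)C(C)(C)C1=O | intermediate
5 | trimethylsilylacetylene | C[Si](C)(C)C#C | starting material
6 | 5-hydroxy-2,2,6,6-tetramethyl-4-[(3S)-4-methyl-1-(trimethylsilyl)pent-1-yn-3-yl]cyclohex-4-ene-1,3-dione | C[Si](C)(C)C#C[C@H](C1=C(O)C(C)(C)C(=O)C(C)(C)C1=O)C(C)C | intermediate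
7 | potassium enolate of 5-hydroxy-2,2,6,6-tetramethyl-4-[(3R)-4-methylpent-1-yn-3-yl]cyclohex-4-ene-1,3-dione | C#C[C@H](C1=C([O-])C(C)(C)C(=O)C(C)(C)C1=O)C(C)C.[K+] | intermediate
8 | 5-(benzyloxy)-2,2,6,6-tetramethyl-4-[(3R)-4-methylpent-1-yn-3-yl]cyclohex-4-ene-1,3-dione | C#C[C@H](C1=C(OCc2ccccc2)C(C)(C)C(=O)C(C)(C)C1=O)C(C)C | intermediate
9 | lithium acetylide of 8, (3R) | [Li]C#C[C@H](C1=C(OCc2ccccc2)C(C)(C)C(=O)C(C)(C)C1=O)C(C)C | intermediate
10 | lithium ynolate, lithium (3R)-3-[2-(benzyloxy)-3,3,5,5-tetramethyl-4,6-dioxocyclohex-1-en-1-yl]-4-methylpent-1-yn-1-olate | [Li+].[O-]C#C[C@H](C1=C(OCc2ccccc2)C(C)(C)C(=O)C(C)(C)C1=O)C(C)C | intermediate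
11 | 5-(benzyloxy)-2,2,6,6-tetramethyl-4-[(3R)-4-methyl-1-(triisopropylsilyloxy)pent-1-yn-3-yl]cyclohex-4-ene-1,3-dione | CC(C)[Si](C(C)C)(C(C)C)OC#C[C@H](C1=C(OCc2ccccc2)C(C)(C)C(=O)C(C)(C)C1=O)C(C)C | intermediate
12 | 5-(benzyloxy)-2,2,6,6-tetramethyl-4-{(1R)-2-methyl-1-[4-oxo-2-(triisopropylsilyloxy)cyclobut-1-en-1-yl]propyl}cyclohex-4-ene-1,3-dione | O=C1CC(O[Si](C(C)C)(C(C)C)C(C)C)=C1[C@H](C2=C(OCc3ccccc3)C(C)(C)C(=O)C(C)(C)C2=O)C(C)C | intermediate
13 | vinylketene, 2-(Bn-arm)-3-(triisopropylsilyloxy)buta-1,3-dien-1-one | O=C=C([C@H](C2=C(OCc3ccccc3)C(C)(C)C(=O)C(C)(C)C2=O)C(C)C)C(=C)O[Si](C(C)C)(C(C)C)C(C)C | intermediate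
14 | vinylcyclobutenone, 2,4-bis(Bn-arm)-3-(triisopropylsilyloxy)-4-[1-(triisopropylsilyloxy)ethenyl]cyclobut-2-en-1-one (CH centres unchanged in space, formal descriptor (S) here; ring C4 as both epimers) | O=C1C([C@H](C2=C(OCc3ccccc3)C(C)(C)C(=O)C(C)(C)C2=O)C(C)C)=C(O[Si](C(C)C)(C(C)C)C(C)C)C1([C@H](C2=C(OCc3ccccc3)C(C)(C)C(=O)C(C)(C)C2=O)C(C)C)C(=C)O[Si](C(C)C)(C(C)C)C(C)C | intermediate
15 | dienylketene, 2,4-bis(Bn-arm)-3,5-bis(triisopropylsilyloxy)hexa-1,3,5-trien-1-one (reactive isomer, ketene carbon and siloxyvinyl group cis on the 3,4-alkene) | O=C=C([C@H](C2=C(OCc3ccccc3)C(C)(C)C(=O)C(C)(C)C2=O)C(C)C)/C(O[Si](C(C)C)(C(C)C)C(C)C)=C([C@H](C2=C(OCc3ccccc3)C(C)(C)C(=O)C(C)(C)C2=O)C(C)C)\C(=C)O[Si](C(C)C)(C(C)C)C(C)C | intermediate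
16 | cyclohexadienone, 2,4-bis(Bn-arm)-3,5-bis(triisopropylsilyloxy)cyclohexa-2,4-dien-1-one | O=C1CC(O[Si](C(C)C)(C(C)C)C(C)C)=C([C@H](C2=C(OCc3ccccc3)C(C)(C)C(=O)C(C)(C)C2=O)C(C)C)C(O[Si](C(C)C)(C(C)C)C(C)C)=C1[C@H](C2=C(OCc3ccccc3)C(C)(C)C(=O)C(C)(C)C2=O)C(C)C | intermediate
17 | 2,4-bis{(1R)-1-[2-(benzyloxy)-3,3,5,5-tetramethyl-4,6-dioxocyclohex-1-en-1-yl]-2-methylpropyl}-3,5-bis(triisopropylsilyloxy)phenol | Oc1cc(O[Si](C(C)C)(C(C)C)C(C)C)c([C@H](C2=C(OCc3ccccc3)C(C)(C)C(=O)C(C)(C)C2=O)C(C)C)c(O[Si](C(C)C)(C(C)C)C(C)C)c1[C@H](C2=C(OCc3ccccc3)C(C)(C)C(=O)C(C)(C)C2=O)C(C)C | intermediate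
18 | hexanoyl chloride | CCCCCC(Cl)=O | starting material
19 | 1-[3,5-bis{(1R)-1-[2-(benzyloxy)-3,3,5,5-tetramethyl-4,6-dioxocyclohex-1-en-1-yl]-2-methylpropyl}-2-hydroxy-4,6-bis(triisopropylsilyloxy)phenyl]hexan-1-one | CCCCCC(=O)c1c(O)c([C@H](C2=C(OCc3ccccc3)C(C)(C)C(=O)C(C)(C)C2=O)C(C)C)c(O[Si](C(C)C)(C(C)C)C(C)C)c([C@H](C2=C(OCc3ccccc3)C(C)(C)C(=O)C(C)(C)C2=O)C(C)C)c1O[Si](C(C)C)(C(C)C)C(C)C | intermediate
20 | 1-[2-hydroxy-3,5-bis{(1R)-1-(2-hydroxy-3,3,5,5-tetramethyl-4,6-dioxocyclohex-1-en-1-yl)-2-methylpropyl}-4,6-bis(triisopropylsilyloxy)phenyl]hexan-1-one | CCCCCC(=O)c1c(O)c([C@H](C2=C(O)C(C)(C)C(=O)C(C)(C)C2=O)C(C)C)c(O[Si](C(C)C)(C(C)C)C(C)C)c([C@H](C2=C(O)C(C)(C)C(=O)C(C)(C)C2=O)C(C)C)c1O[Si](C(C)C)(C(C)C)C(C)C | intermediate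
21 | myrtucommulone F, 1-{2,4,6-trihydroxy-3,5-bis[(1R)-1-(2-hydroxy-3,3,5,5-tetramethyl-4,6-dioxocyclohex-1-en-1-yl)-2-methylpropyl]phenyl}hexan-1-one | CCCCCC(=O)c1c(O)c([C@H](C2=C(O)C(C)(C)C(=O)C(C)(C)C2=O)C(C)C)c(O)c([C@H](C2=C(O)C(C)(C)C(=O)C(C)(C)C2=O)C(C)C)c1O | target

**Step count**

Total steps: 9. Longest linear sequence: 9 steps (steps 1 to 9 from syncarpic acid; step 5 branches from and rejoins the same intermediate 11).

**Steps most likely to fail**

Step 6 (bears the label). The push–pull stabilised siloxycyclobutenone may fail to open, or the hindered vinylketene may dimerise or be captured by the phenol product faster than it adds the equally hindered alkyne. The fallback uses known biomimetic chemistry; it sets out from 4 and 18 and comes back at 21. Phloroglucinol (Oc1cc(O)cc(O)c1, commercial) is C-acylated with 18 and AlCl3 to 1-(2,4,6-trihydroxyphenyl)hexan-1-one F1. F1 is then taken through two successive Friedel–Crafts-type Michael additions to 4 (2 equiv) in THF, catalysed by lithium aluminium bis(binaphtholate), LiAl(C20H12O2)2, using the BINOL antipode that favours the (R)-CH centre. The reaction passes through the mono-adduct 1-{2,4,6-trihydroxy-3-[(1R)-1-(2-hydroxy-3,3,5,5-tetramethyl-4,6-dioxocyclohex-1-en-1-yl)-2-methylpropyl]phenyl}hexan-1-one F2 and should give 21 directly. The meso diastereomer would be removed by chromatography and the enantiomeric purity raised by crystallisation or preparative chromatography on a chiral phase.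

Step 2. The alkene faces may be poorly discriminated, or formation and addition of the copper acetylide of the silylacetylene may be sluggish in the aqueous medium. The fallback sets out from 4 and 5 and comes back at 6. Compound 5 is deprotonated with EtMgBr to [(trimethylsilyl)ethynyl]magnesium bromide F3, which adds to 4 in THF at −78 °C in a conjugate addition (the three carbonyl groups are shielded by the gem-dimethyl groups) to give racemic 5-hydroxy-2,2,6,6-tetramethyl-4-[4-methyl-1-(trimethylsilyl)pent-1-yn-3-yl]cyclohex-4-ene-1,3-dione F4. This acidic enol is resolved by crystallisation of its salt with 1-phenylethylamine (whichever enantiomer crystallises the wanted acid), the 1-phenylethylammonium salt of (S)-6 F5. Acidification of F5 with dilute HCl returns 6.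

Step 7. The Lewis acid may strip benzyl or silyl groups, or close the phenol oxygen onto the neighbouring enol ether carbon, or acylate on oxygen, in competition with C-acylation at the crowded C1. The fallback sets out from 17 and comes back at 19. Magnesium-mediated ortho-formylation (MgCl2, Et3N, paraformaldehyde, MeCN, 60–80 °C) should give 3,5-bis(Bn-arm)-2-hydroxy-4,6-bis(triisopropylsilyloxy)benzaldehyde F6. Addition of n-C5H11MgBr with CeCl3 in THF at −78 °C, selective for the aldehyde over the hindered ketones and vinylogous esters, should give the benzylic alcohol 1-[3,5-bis(Bn-arm)-2-hydroxy-4,6-bis(triisopropylsilyloxy)phenyl]hexan-1-ol F7 as a mixture of carbinol epimers. Oxidation with MnO2 in CH2Cl2 returns 19.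

**Further compounds**

F1 | step 6 | 1-(2,4,6-trihydroxyphenyl)hexan-1-one | CCCCCC(=O)c1c(O)cc(O)cc1O
F2 | step 6 | 1-{2,4,6-trihydroxy-3-[(1R)-1-(2-hydroxy-3,3,5,5-tetramethyl-4,6-dioxocyclohex-1-en-1-yl)-2-methylpropyl]phenyl}hexan-1-one | CCCCCC(=O)c1c(O)cc(O)c([C@H](C2=C(O)C(C)(C)C(=O)C(C)(C)C2=O)C(C)C)c1O
F3 | step 2 | [(trimethylsilyl)ethynyl]magnesium bromide | C[Si](C)(C)C#C[Mg]Br
F4 | step 2 | racemic 5-hydroxy-2,2,6,6-tetramethyl-4-[4-methyl-1-(trimethylsilyl)pent-1-yn-3-yl]cyclohex-4-ene-1,3-dione | C[Si](C)(C)C#CC(C1=C(O)C(C)(C)C(=O)C(C)(C)C1=O)C(C)C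
F5 | step 2 | 1-phenylethylammonium salt of (S)-6 (amine stereochemistry not shown) | C[Si](C)(C)C#C[C@H](C1=C([O-])C(C)(C)C(=O)C(C)(C)C1=O)C(C)C.CC([NH3+])c1ccccc1
F6 | step 7 | 3,5-bis{(1R)-1-[2-(benzyloxy)-3,3,5,5-tetramethyl-4,6-dioxocyclohex-1-en-1-yl]-2-methylpropyl}-2-hydroxy-4,6-bis(triisopropylsilyloxy)benzaldehyde | O=Cc1c(O)c([C@H](C2=C(OCc3ccccc3)C(C)(C)C(=O)C(C)(C)C2=O)C(C)C)c(O[Si](C(C)C)(C(C)C)C(C)C)c([C@H](C2=C(OCc3ccccc3)C(C)(C)C(=O)C(C)(C)C2=O)C(C)C)c1O[Si](C(C)C)(C(C)C)C(C)C
F7 | step 7 | 1-[3,5-bis{(1R)-1-[2-(benzyloxy)-3,3,5,5-tetramethyl-4,6-dioxocyclohex-1-en-1-yl]-2-methylpropyl}-2-hydroxy-4,6-bis(triisopropylsilyloxy)phenyl]hexan-1-ol (both carbinol epimers) | CCCCCC(O)c1c(O)c([C@H](C2=C(OCc3ccccc3)C(C)(C)C(=O)C(C)(C)C2=O)C(C)C)c(O[Si](C(C)C)(C(C)C)C(C)C)c([C@H](C2=C(OCc3ccccc3)C(C)(C)C(=O)C(C)(C)C2=O)C(C)C)c1O[Si](C(C)C)(C(C)C)C(C)C
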